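**Strategy**

Everything rests on disconnecting the aryl ether bond O1–C8a, the link through which oxygen joins the stereogenic benzylic carbon C2 of ring C to ring A. Ring C is closed by a palladium-catalysed intramolecular C–O coupling between a free secondary alcohol and an aryl bromide; since the coupling leaves the C2–O bond intact, the (S) configuration set beforehand by catalytic asymmetric ketone reduction passes unchanged into the flavan. The cyclisation precursor is an open-chain (1S)-1,3-diarylpropan-1-ol in which the ring A aryl carries bromine at the future C8a, the prenyl group, two MOM ethers and a silyl-protected C4 carbinol that is oxidised to the ketone after ring closure.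

Key step: step 10

Assumption: the silyloxy-bearing carbon (future C4) is carried as a mixture of both configurations from step 7 to step 11, because it becomes the carbonyl carbon in step 12; i-PrMgCl·LiCl and LiN(i-Pr)2 are used as commercial solutions.

**Route**

Step 1
Reactants: 1 5-bromoresorcinol
Product: 2 1-bromo-3,5-bis(methoxymethoxy)benzene
Conditions: MOMCl (2.5 equiv), i-Pr2NEt (3 equiv), CH2Cl2, 0 °C → rt
Reagents that add atoms: chloromethyl methyl ether (MOMCl), COCCl
Why: Double O-alkylation of the phenols with MOMCl under amine base (Williamson-type acetal protection) should be clean, and the MOM ethers tolerate the organomagnesium, organolithium, palladium and fluoride steps that follow.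

Step 2
Reactants: 2 1-bromo-3,5-bis(methoxymethoxy)benzene
Product: 3 3-bromo-2,4-diiodo-1,5-bis(methoxymethoxy)benzene
Conditions: NIS (2.3 equiv), CF3CO2H (10 mol %), MeCN, 0 °C → rt, dark
Reagents that add atoms: N-iodosuccinimide (NIS), O=C1CCC(=O)N1I
Why: Electrophilic aromatic iodination is expected at the two equivalent bromine-flanked positions, each para to one MOM ether and ortho to the other, the position between the two ethers being the slowest to react as in the 4,6-dihalogenation of resorcinol diethers, whereas metalation with amide bases would go between the ethers and is therefore avoided.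

Step 3
Reactants: 3 3-bromo-2,4-diiodo-1,5-bis(methoxymethoxy)benzene; 4 prenyl bromide
Product: 6 3-bromo-2-iodo-1,5-bis(methoxymethoxy)-4-(3-methylbut-2-en-1-yl)benzene, via arylmagnesium chloride 5 (not isolated)
Conditions: i-PrMgCl·LiCl (1.05 equiv), THF, −40 °C; then CuI (10 mol %), prenyl bromide (1.3 equiv), −40 → 0 °C
Reagents that add atoms: none
Why: Iodine–magnesium exchange is much faster at C–I than at C–Br and stops after one exchange because the arylmagnesium is deactivated, the two iodines are equivalent so no regiochemical choice arises, and copper-catalysed allylic substitution of prenyl bromide at its unhindered CH2 terminus should give the linear prenyl arene.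

Step 4
Reactants: 6 3-bromo-2-iodo-1,5-bis(methoxymethoxy)-4-(3-methylbut-2-en-1-yl)benzene
Product: 8 2-bromo-4,6-bis(methoxymethoxy)-3-(3-methylbut-2-en-1-yl)benzaldehyde, via arylmagnesium chloride 7 (not isolated)
Conditions: i-PrMgCl·LiCl (1.1 equiv), THF, −40 °C; DMF (3 equiv), −40 → 0 °C; aq. NH4Cl
Reagents that add atoms: N,N-dimethylformamide (DMF), CN(C)C=O
Why: A second iodine–magnesium exchange at the remaining C–I bond followed by formylation with DMF (Bouveault aldehyde synthesis) places the aldehyde carbon, the future C4, beside bromine, while the ortho-bromoarylmagnesium is kept cold enough to avoid aryne formation.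

Step 5
Reactants: 9 4-bromo-2-iodoanisole; 4 prenyl bromide
Product: 11 4-bromo-1-methoxy-2-(3-methylbut-2-en-1-yl)benzene, via arylmagnesium chloride 10 (not isolated)
Conditions: i-PrMgCl·LiCl (1.05 equiv), THF, −30 °C; then CuI (10 mol %), prenyl bromide (1.3 equiv), −30 → 0 °C
Reagents that add atoms: none
Why: Iodine–magnesium exchange is selective for C–I over C–Br, and the copper-catalysed coupling with prenyl bromide installs the ring B prenyl group ortho to methoxy without touching the bromide needed next.

Step 6
Reactants: 11 4-bromo-1-methoxy-2-(3-methylbut-2-en-1-yl)benzene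
Product: 13 1-[4-methoxy-3-(3-methylbut-2-en-1-yl)phenyl]ethan-1-one, via aryllithium 12 (not isolated)
Conditions: n-BuLi (1.05 equiv), THF, −78 °C; MeC(O)N(OMe)Me (1.3 equiv), −78 → 0 °C; aq. NH4Cl
Reagents that add atoms: N-methoxy-N-methylacetamide, CON(C)C(C)=O
Why: Bromine–lithium exchange followed by acylation with the N-methoxy-N-methylamide (Weinreb ketone synthesis) stops at the methyl ketone because the chelated tetrahedral adduct survives until work-up.

Step 7
Reactants: 13 1-[4-methoxy-3-(3-methylbut-2-en-1-yl)phenyl]ethan-1-one; 8 2-bromo-4,6-bis(methoxymethoxy)-3-(3-methylbut-2-en-1-yl)benzaldehyde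
Product: 15 racemic 3-[2-bromo-4,6-bis(methoxymethoxy)-3-(3-methylbut-2-en-1-yl)phenyl]-3-hydroxy-1-[4-methoxy-3-(3-methylbut-2-en-1-yl)phenyl]propan-1-one, via lithium enolate 14 (not isolated)
Conditions: LiN(i-Pr)2 (1.05 equiv), THF, −78 °C; then 8, −78 °C; aq. NH4Cl at −78 °C
Reagents that add atoms: none
Why: Kinetic deprotonation gives the lithium enolate, whose aldol addition to the non-enolisable aldehyde forms the C3–C4 bond, and the new carbinol centre (future C4) is formed without control, which is harmless because it is later oxidised.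

Step 8
Reactants: 15 racemic aldol
Product: 16 racemic 3-[2-bromo-4,6-bis(methoxymethoxy)-3-(3-methylbut-2-en-1-yl)phenyl]-3-(tert-butyldimethylsilyloxy)-1-[4-methoxy-3-(3-methylbut-2-en-1-yl)phenyl]propan-1-one
Conditions: t-BuMe2SiOTf (1.3 equiv), 2,6-lutidine (2.5 equiv), CH2Cl2, −78 → −40 °C
Reagents that add atoms: tert-butyldimethylsilyl trifluoromethanesulfonate, CC(C)(C)[Si](C)(C)OS(=O)(=O)C(F)(F)F
Why: O-Silylation of the secondary alcohol with the silyl triflate and a hindered pyridine base at low temperature outruns retro-aldol cleavage and dehydration, and removes the β-hydroxy ketone that would not survive the basic coupling.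

Step 9
Reactants: 16 racemic β-silyloxy ketone
Product: 17 (1S)-3-[2-bromo-4,6-bis(methoxymethoxy)-3-(3-methylbut-2-en-1-yl)phenyl]-3-(tert-butyldimethylsilyloxy)-1-[4-methoxy-3-(3-methylbut-2-en-1-yl)phenyl]propan-1-ol (both epimers at C3)
Conditions: (R)-methyl CBS oxazaborolidine [(3aR)-1-methyl-3,3-diphenyltetrahydro-1H,3H-pyrrolo[1,2-c][1,3,2]oxazaborole] (20 mol %), catecholborane (2 equiv), toluene, −78 → −40 °C; then MeOH, H2O
Reagents that add atoms: none
Why: In this Corey–Bakshi–Shibata reduction the (R)-oxazaborolidine binds the ketone with the aryl group as the large substituent and delivers hydride to the Re face, which should give the (1S)-carbinol (future C2) under catalyst control for both epimers at the silyloxy carbon, and catecholborane is the hydride source because BH3 would hydroborate the two prenyl groups.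

Step 10
Reactants: 17 (1S)-bromo alcohol
Product: 18 (2S)-4-(tert-butyldimethylsilyloxy)-5,7-bis(methoxymethoxy)-4'-methoxy-8,3'-bis(3-methylbut-2-en-1-yl)flavan (both epimers at C4)
Conditions: Pd(OAc)2 (5 mol %), 2-(di-tert-butylphosphino)-1,1'-binaphthyl (7.5 mol %), Cs2CO3 (1.5 equiv), toluene, 80 °C
Reagents that add atoms: none
Why: Zerovalent palladium bearing one bulky phosphine inserts into the C8a–Br bond, Cs2CO3 deprotonates the coordinated C2 hydroxyl so that the alkoxide replaces bromide on divalent palladium, and C(sp2)–O reductive elimination releases the flavan. The closest known reaction type is the intramolecular Buchwald–Hartwig etherification of 3-(2-bromoaryl)propanols bearing secondary alcohols to give chromans. Ring C closes as a six-membered oxacycle by contraction of a seven-membered aryl(alkoxo)palladacycle (Pd, C8a, C4a, C4, C3, C2, O1) in the reductive elimination. No stereocentre is created: the bond from C2 to oxygen is a spectator, so the (S) configuration from step 9 is retained, and C4 stays a mixture. The step needs reductive elimination to outrun β-hydride elimination at C2–H, which the bulky electron-rich di-tert-butylphosphine should secure. Chemoselectivity is built into the substrate because only the C2 hydroxyl is free, the silylated C4 oxygen could at most close a four-membered ring, and the prenyl alkenes offer only strained 4-exo or 5-endo carbopalladation paths.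

Step 11
Reactants: 18 silyl-protected flavan
Product: 19 (2S)-5,7-bis(methoxymethoxy)-4'-methoxy-8,3'-bis(3-methylbut-2-en-1-yl)flavan-4-ol (both epimers at C4)
Conditions: Bu4NF (1.5 equiv), THF, 0 °C → rt
Reagents that add atoms: none
Why: Fluoride cleaves the Si–O bond (desilylation driven by Si–F bond formation) under basic conditions that leave the MOM acetals, the aryl ether and C2 untouched.

Step 12
Reactants: 19 flavan-4-ol
Product: 20 (2S)-5,7-bis(methoxymethoxy)-4'-methoxy-8,3'-bis(3-methylbut-2-en-1-yl)flavan-4-one
Conditions: Dess–Martin periodinane [1,1,1-triacetoxy-1,1-dihydro-1,2-benziodoxol-3(1H)-one] (1.3 equiv), NaHCO3 (5 equiv), CH2Cl2, 0 °C → rt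
Reagents that add atoms: none
Why: Dess–Martin oxidation converts both epimeric benzylic C4 alcohols into the one ketone under buffered, non-basic conditions, so neither the MOM ethers nor the C2 centre (which could only scramble by base-induced ring opening to the chalcone) is put at risk.

Step 13
Reactants: 20 bis-MOM flavanone
Product: 21 (2S)-5,7-dihydroxy-4'-methoxy-8,3'-bis(3-methylbut-2-en-1-yl)flavan-4-one (target)
Conditions: 3 M aq. HCl, MeOH, 40 °C
Reagents that add atoms: none
Why: Acid-catalysed methanolysis of the two MOM acetals via oxocarbenium ions frees the 5- and 7-hydroxyls under conditions mild enough for the prenyl groups, and the C2 configuration is unaffected because no bond to C2 is broken.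

**Compound list**

1 | 5-bromoresorcinol (5-bromobenzene-1,3-diol) | Oc1cc(O)cc(Br)c1 | starting material
2 | 1-bromo-3,5-bis(methoxymethoxy)benzene | COCOc1cc(Br)cc(OCOC)c1 | intermediate
3 | 3-bromo-2,4-diiodo-1,5-bis(methoxymethoxy)benzene | COCOc1cc(OCOC)c(I)c(Br)c1I | intermediate
4 | prenyl bromide (1-bromo-3-methylbut-2-ene) | CC(C)=CCBr | starting material
5 | [2-bromo-3-iodo-4,6-bis(methoxymethoxy)phenyl]magnesium chloride (not isolated) | COCOc1cc(OCOC)c([Mg]Cl)c(Br)c1I | intermediate
6 | 3-bromo-2-iodo-1,5-bis(methoxymethoxy)-4-(3-methylbut-2-en-1-yl)benzene | COCOc1cc(OCOC)c(CC=C(C)C)c(Br)c1I | intermediate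
7 | [2-bromo-4,6-bis(methoxymethoxy)-3-(3-methylbut-2-en-1-yl)phenyl]magnesium chloride (not isolated) | COCOc1cc(OCOC)c(CC=C(C)C)c(Br)c1[Mg]Cl | intermediate
8 | 2-bromo-4,6-bis(methoxymethoxy)-3-(3-methylbut-2-en-1-yl)benzaldehyde | COCOc1cc(OCOC)c(CC=C(C)C)c(Br)c1C=O | intermediate
9 | 4-bromo-2-iodoanisole (4-bromo-2-iodo-1-methoxybenzene) | COc1ccc(Br)cc1I | starting material
10 | (5-bromo-2-methoxyphenyl)magnesium chloride (not isolated) | COc1ccc(Br)cc1[Mg]Cl | intermediate
11 | 4-bromo-1-methoxy-2-(3-methylbut-2-en-1-yl)benzene | COc1ccc(Br)cc1CC=C(C)C | intermediate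
12 | [4-methoxy-3-(3-methylbut-2-en-1-yl)phenyl]lithium (not isolated) | COc1ccc([Li])cc1CC=C(C)C | intermediate
13 | 1-[4-methoxy-3-(3-methylbut-2-en-1-yl)phenyl]ethan-1-one | COc1ccc(C(C)=O)cc1CC=C(C)C | intermediate
14 | lithium 1-[4-methoxy-3-(3-methylbut-2-en-1-yl)phenyl]ethen-1-olate (not isolated) | COc1ccc(C(=C)O[Li])cc1CC=C(C)C | intermediate
15 | racemic 3-[2-bromo-4,6-bis(methoxymethoxy)-3-(3-methylbut-2-en-1-yl)phenyl]-3-hydroxy-1-[4-methoxy-3-(3-methylbut-2-en-1-yl)phenyl]propan-1-one | COc1ccc(C(=O)CC(O)c2c(OCOC)cc(OCOC)c(CC=C(C)C)c2Br)cc1CC=C(C)C | intermediate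
16 | racemic 3-[2-bromo-4,6-bis(methoxymethoxy)-3-(3-methylbut-2-en-1-yl)phenyl]-3-(tert-butyldimethylsilyloxy)-1-[4-methoxy-3-(3-methylbut-2-en-1-yl)phenyl]propan-1-one | COc1ccc(C(=O)CC(O[Si](C)(C)C(C)(C)C)c2c(OCOC)cc(OCOC)c(CC=C(C)C)c2Br)cc1CC=C(C)C | intermediate
17 | (1S)-3-[2-bromo-4,6-bis(methoxymethoxy)-3-(3-methylbut-2-en-1-yl)phenyl]-3-(tert-butyldimethylsilyloxy)-1-[4-methoxy-3-(3-methylbut-2-en-1-yl)phenyl]propan-1-ol, both epimers at C3 | COc1ccc([C@@H](O)CC(O[Si](C)(C)C(C)(C)C)c2c(OCOC)cc(OCOC)c(CC=C(C)C)c2Br)cc1CC=C(C)C | intermediate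
18 | (2S)-4-(tert-butyldimethylsilyloxy)-5,7-bis(methoxymethoxy)-4'-methoxy-8,3'-bis(3-methylbut-2-en-1-yl)flavan, both epimers at C4 | COc1ccc([C@@H]2CC(O[Si](C)(C)C(C)(C)C)c3c(OCOC)cc(OCOC)c(CC=C(C)C)c3O2)cc1CC=C(C)C | intermediate
19 | (2S)-5,7-bis(methoxymethoxy)-4'-methoxy-8,3'-bis(3-methylbut-2-en-1-yl)flavan-4-ol, both epimers at C4 | COc1ccc([C@@H]2CC(O)c3c(OCOC)cc(OCOC)c(CC=C(C)C)c3O2)cc1CC=C(C)C | intermediate
20 | (2S)-5,7-bis(methoxymethoxy)-4'-methoxy-8,3'-bis(3-methylbut-2-en-1-yl)flavan-4-one | COc1ccc([C@@H]2CC(=O)c3c(OCOC)cc(OCOC)c(CC=C(C)C)c3O2)cc1CC=C(C)C | intermediate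
21 | (2S)-5,7-dihydroxy-4'-methoxy-8,3'-bis(3-methylbut-2-en-1-yl)flavan-4-one | COc1ccc([C@@H]2CC(=O)c3c(O)cc(O)c(CC=C(C)C)c3O2)cc1CC=C(C)C | target

**Step count and risks**

Total step count: 13. Longest linear sequence: 11 steps (steps 1–4 and 7–13, from 1); the ring B branch (steps 5 and 6) joins at step 7.

Steps most likely to fail:

1. Step 10 (key step). Oxidative addition into the doubly ortho-substituted C8a–Br bond may be slow. β-Hydride elimination from the palladium alkoxide may then compete, with loss of bromine and oxidation at C2. A base-induced 1,3-shift of the silyl group from the C4 oxygen to the C2 oxygen is also possible; it is reversible and only the C2 alkoxide can cyclise. The fallback moves the ring closure from O1–C8a to O1–C2 and uses an SN2 etherification with inversion. It sets out from ketone 16, which would be reduced with the (S)-enantiomer of the oxazaborolidine and catecholborane to the (1R)-alcohol F1. Deprotonation with n-BuLi, bromine–lithium exchange with t-BuLi at −78 °C and trapping with B(OMe)3 should give the arylboronic acid F2, oxidised in the same flask with NaOH/H2O2 to the phenol F3. A Mitsunobu reaction (PPh3, diisopropyl azodicarboxylate, THF, 0 °C) should then close ring C with inversion at C2, and the route is rejoined at 18.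

2. Step 2. The second iodination may stall next to the bromo-iodo pair, iodine may enter between the two ethers, or the acid co-catalyst may remove a MOM group. The fallback reverses the order of protection and halogenation so that the more activated free phenol is iodinated without any acetal present. It sets out from 1, which with ICl (2.1 equiv, Et2O, 0 °C → rt) should give 5-bromo-4,6-diiodobenzene-1,3-diol F4, by analogy with the 4,6-diiodination of resorcinol. Protection with MOMCl and i-Pr2NEt as in step 1 then rejoins the route at 3.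

3. Step 13. Protic acid may cyclise the C8 prenyl group onto the freed 7-hydroxyl (chroman formation), add HCl or methanol across the prenyl alkenes, or erode the C2 configuration through reversible ring opening. The fallback replaces hydrolysis by silyl transfer under buffered, aprotic conditions. It sets out from 20, which with Me3SiOTf and 2,2'-bipyridyl (MeCN, 0 °C → rt) should exchange both aryl MOM ethers for silyl ethers to give the bis(trimethylsilyl) ether F5. Brief stirring with water then hydrolyses the aryl silyl ethers and rejoins the route at 21.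

**Further compounds**

F1 | step 10 | (1R)-3-[2-bromo-4,6-bis(methoxymethoxy)-3-(3-methylbut-2-en-1-yl)phenyl]-3-(tert-butyldimethylsilyloxy)-1-[4-methoxy-3-(3-methylbut-2-en-1-yl)phenyl]propan-1-ol, both epimers at C3 | COc1ccc([C@H](O)CC(O[Si](C)(C)C(C)(C)C)c2c(OCOC)cc(OCOC)c(CC=C(C)C)c2Br)cc1CC=C(C)C
F2 | step 10 | [2-{(3R)-1-(tert-butyldimethylsilyloxy)-3-hydroxy-3-[4-methoxy-3-(3-methylbut-2-en-1-yl)phenyl]propyl}-3,5-bis(methoxymethoxy)-6-(3-methylbut-2-en-1-yl)phenyl]boronic acid, both epimers at the silyloxy carbon (not isolated) | COc1ccc([C@H](O)CC(O[Si](C)(C)C(C)(C)C)c2c(OCOC)cc(OCOC)c(CC=C(C)C)c2B(O)O)cc1CC=C(C)C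
F3 | step 10 | 2-{(3R)-1-(tert-butyldimethylsilyloxy)-3-hydroxy-3-[4-methoxy-3-(3-methylbut-2-en-1-yl)phenyl]propyl}-3,5-bis(methoxymethoxy)-6-(3-methylbut-2-en-1-yl)phenol, both epimers at the silyloxy carbon | COc1ccc([C@H](O)CC(O[Si](C)(C)C(C)(C)C)c2c(OCOC)cc(OCOC)c(CC=C(C)C)c2O)cc1CC=C(C)C
F4 | step 2 | 5-bromo-4,6-diiodobenzene-1,3-diol | Oc1cc(O)c(I)c(Br)c1I
F5 | step 13 | (2S)-4'-methoxy-8,3'-bis(3-methylbut-2-en-1-yl)-5,7-bis(trimethylsilyloxy)flavan-4-one | COc1ccc([C@@H]2CC(=O)c3c(O[Si](C)(C)C)cc(O[Si](C)(C)C)c(CC=C(C)C)c3O2)cc1CC=C(C)C
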